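Target is made at a rate equal to the last step's constant times c(partner) times c(catalyst intermediate), so at the mark, 5.0% conversion of the starting material, I need to know how much catalyst is bound and how much partner has dissolved.

starting material 1.0 M; solid reagent 2.50 M; free catalyst 10 mM

    starting material + free catalyst ⇌ free catalyst + open intermediate (K1 = 0.32, k1 = 0.99 L mol⁻¹ h⁻¹)
    free catalyst + open intermediate ⇌ catalyst intermediate (K2 = 0.33 L mol⁻¹, k2 = 40 L mol⁻¹ h⁻¹)
    partner + catalyst intermediate → free catalyst + target (k3 = 5.4 L mol⁻¹ h⁻¹)
    solid reagent ⇌ partner, rate k4*(cs4 - [partner]) while solid is left; crystals form when [partner] > cs4 (cs4 = 0.78 M, k4 = 0.010 h⁻¹)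

* the form that holds most of the catalyst when 5.0% of the starting material are converted (free catalyst / catalyst intermediate)
* its share of the catalyst then
* factor on the rate of making target when 5.0% of the starting material are converted if free catalyst is charged twice over
* factor on the rate when 5.0% of the starting material are converted if free catalyst is charged at 100 mM instead

I set this flask beside its neighbour, which is charged with 100 mM of free catalyst instead. Catalyst intermediate lasts about 0.00825 h before it releases its catalyst. With the forward first step, the mark comes at about

time to mark = 5.05 h here, 0.505 h in the neighbour.

That lifetime is far shorter than the time to the mark even in the neighbour, so I take the second step as settled in both flasks. With x the second step's equilibrium constant times c(open intermediate), and c(open intermediate) about 0.0500 M at the mark: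

bound share = x / (1 + x) = 1.62%

I carry this bound share, the fraction of the catalyst tied up at a given c(open intermediate) with the second step settled. In this flask the resting state is therefore free catalyst, holding 98.4%.

Partner dissolves at about 0.00780 M h⁻¹ while c(partner) stays well below solubility, so

c(partner) at mark = 0.0394 M here, 0.00394 M in the neighbour.

In my reckoning the neighbour has ten times the bound catalyst but reaches the mark with less partner, and the two changes cancel. By this reckoning both flasks come to about 3.45 × 10⁻⁵ M h⁻¹, which gives factors of 1.00 for the doubled charge and 1.00 for the neighbour.

The forecast says free catalyst at 98.4%, with factors 1.01 and 0.99, since “the two effects almost cancel”.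

The simulation gives free catalyst at 98.4%, with factors 1.01 and 0.987. This flask reaches the mark at 5.70 h, later than my 5.05 h, and makes target there at 3.75 × 10⁻⁵ M h⁻¹. Its catalyst intermediate holds 1.61% of the catalyst, against a bound share of 1.62%. For the flask charged with 100 mM, my bound share is again 1.62%, and catalyst intermediate holds 1.55% of the catalyst there at the same conversion.

All constants stand for no real mixture; the run is a simulation.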